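**Strategy.** The target is a succinic acid half-ester whose adjacent methines C2 (bearing ring A) and C3 (bearing the CH2 of ring B) each carry a carboxyl carbon, C1 (acid) and C4 (ester), in the erythro relation. Both the C1–C2 and C3–C4 bonds are therefore cut back to the Z alkene ring A–CH=CH–CH2–ring B. One palladium-catalysed oxidative bis-methoxycarbonylation adds two CO-derived ester groups to the same face and sets both stereocentres. The precursor is a Z-1,3-diarylpropene with both phenols as triisopropylsilyl ethers and the prenyl group in place. The two esters are later told apart by alkaloid-controlled methanolysis of the cis anhydride.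

Key step: step 9

Assumption: the face chosen by the bis(oxazoline)–palladium catalyst on this Z alkene cannot be predicted from precedent; the ligand, commercial in both hands, is used as the enantiomer leading to (2R,3R)-17.

Design notes:
- Triisopropylsilyl ethers are used on both phenols because they should survive the organometallic, hydride and tin hydroxide steps and still leave with fluoride without acid; acid would cyclise the ortho-prenylphenol.
- Methanol is the nucleophile of the key step because it has the best precedent there, and methyl esters can be cleaved later without touching aryl silyl ethers.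
- C1 and C4 are both flanked by a tertiary carbon, so steric bias between them is small. The choice of carbonyl is therefore handed to a chiral amine acting on the cis anhydride.
- Any (2S,3S) material passing step 9 should be opened by the same amine at the other carbonyl and so leave as a separable constitutional isomer.

**Route**

Step 1
Reactants: 1 methyl 4-bromo-3-hydroxybenzoate
Product: 2 methyl 4-bromo-3-(triisopropylsilyloxy)benzoate
Conditions: TIPSCl, imidazole, DMF, 20 °C
Reagents that add atoms: chlorotriisopropylsilane, CC(C)[Si](Cl)(C(C)C)C(C)C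
Why: Imidazole-promoted silylation of the phenol (substitution at silicon); the hindered triisopropylsilyl ether should survive organozinc, hydride, butyllithium and tin hydroxide and still leave with fluoride at the end.

Step 2
Reactants: 2 methyl 4-bromo-3-(triisopropylsilyloxy)benzoate; 3 prenyl bromide (1-bromo-3-methylbut-2-ene)
Product: 5 methyl 4-(3-methylbut-2-enyl)-3-(triisopropylsilyloxy)benzoate, via prenylzinc bromide 4 (not isolated)
Conditions: Zn dust, LiCl, THF, 0 °C; then 2, Pd(OAc)2 (2 mol%), CPhos (2-dicyclohexylphosphino-2',6'-bis(dimethylamino)biphenyl, 4 mol%), THF, 20 °C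
Reagents that add atoms: none
Why: Negishi coupling, in which the allylzinc from zinc insertion transmetallates to the arylpalladium bromide and the CPhos ligand favours reductive elimination at the unsubstituted allyl terminus, so the linear prenyl arene and not the 1,1-dimethylallyl isomer is expected, while the methyl ester is inert to the allylzinc at room temperature.

Step 3
Reactants: 5 methyl 4-(3-methylbut-2-enyl)-3-(triisopropylsilyloxy)benzoate
Product: 6 benzylic alcohol [4-(3-methylbut-2-enyl)-3-(triisopropylsilyloxy)phenyl]methanol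
Conditions: i-Bu2AlH, CH2Cl2, −78 to 0 °C; aq. potassium sodium tartrate
Reagents that add atoms: none
Why: Hydride reduction of the aryl ester to the benzylic alcohol, with the aryl silyl ether and the trisubstituted alkene inert to i-Bu2AlH at low temperature.

Step 4
Reactants: 6 benzylic alcohol [4-(3-methylbut-2-enyl)-3-(triisopropylsilyloxy)phenyl]methanol
Product: 7 benzylic bromide 4-(bromomethyl)-1-(3-methylbut-2-enyl)-2-(triisopropylsilyloxy)benzene
Conditions: CBr4, PPh3, CH2Cl2, 0 °C
Reagents that add atoms: carbon tetrabromide, BrC(Br)(Br)Br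
Why: Appel reaction, an SN2 displacement of the activated benzylic oxygen by bromide under neutral conditions that leave the prenyl alkene and the silyl ether alone.

Step 5
Reactants: 8 4-hydroxybenzaldehyde
Product: 9 4-(triisopropylsilyloxy)benzaldehyde
Conditions: TIPSCl, imidazole, DMF, 20 °C
Reagents that add atoms: chlorotriisopropylsilane, CC(C)[Si](Cl)(C(C)C)C(C)C
Why: Imidazole-promoted silylation of the phenol, placing the same robust protecting group on ring A.

Step 6
Reactants: 9 4-(triisopropylsilyloxy)benzaldehyde
Product: 10 dibromoalkene 1-(2,2-dibromoethenyl)-4-(triisopropylsilyloxy)benzene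
Conditions: CBr4, PPh3, CH2Cl2, 0 °C
Reagents that add atoms: carbon tetrabromide, BrC(Br)(Br)Br
Why: First half of the Corey–Fuchs alkyne synthesis, a Wittig-type olefination of the aldehyde by the dibromomethylene ylide formed from CBr4 and PPh3.

Step 7
Reactants: 10 dibromoalkene 1-(2,2-dibromoethenyl)-4-(triisopropylsilyloxy)benzene; 7 benzylic bromide 4-(bromomethyl)-1-(3-methylbut-2-enyl)-2-(triisopropylsilyloxy)benzene
Product: 13 alkyne 1-[4-(triisopropylsilyloxy)phenyl]-3-[4-(3-methylbut-2-enyl)-3-(triisopropylsilyloxy)phenyl]prop-1-yne, via lithium arylacetylide 11 (not isolated), via arylethynylzinc bromide 12 (not isolated)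
Conditions: n-BuLi (2.1 equiv), THF, −78 °C; ZnBr2, −78 to 0 °C; then 7, PdCl2(DPEphos) (3 mol%), THF, 20 °C
Reagents that add atoms: none
Why: Second half of the Corey–Fuchs sequence (bromine–lithium exchange, 1,2-shift and deprotonation to the lithium acetylide), transmetallation to zinc and Negishi sp–sp3 coupling with the benzylic bromide, a base-free bond formation that should avoid isomerisation of the doubly activated propargylic CH2 to the allene.

Step 8
Reactants: 13 alkyne 1-[4-(triisopropylsilyloxy)phenyl]-3-[4-(3-methylbut-2-enyl)-3-(triisopropylsilyloxy)phenyl]prop-1-yne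
Product: 14 Z alkene (Z)-1-[4-(triisopropylsilyloxy)phenyl]-3-[4-(3-methylbut-2-enyl)-3-(triisopropylsilyloxy)phenyl]prop-1-ene
Conditions: H2 (1 atm), Pd/CaCO3 poisoned with Pb(OAc)2, quinoline, EtOAc, 20 °C, stopped after one equivalent of H2
Reagents that add atoms: none
Why: Lindlar-type semi-hydrogenation, in which both hydrogens reach one face of the alkyne on the poisoned palladium surface to give the Z alkene, while the trisubstituted prenyl alkene is too hindered to be reduced.

Step 9
Reactants: 14 Z alkene (Z)-1-[4-(triisopropylsilyloxy)phenyl]-3-[4-(3-methylbut-2-enyl)-3-(triisopropylsilyloxy)phenyl]prop-1-ene; 15 carbon monoxide (two molecules incorporated); 16 methanol (two molecules incorporated)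
Product: 17 dimethyl (2R,3R)-2-[4-(triisopropylsilyloxy)phenyl]-3-{[4-(3-methylbut-2-enyl)-3-(triisopropylsilyloxy)phenyl]methyl}butanedioate
Conditions: Pd(OCOCF3)2 (5 mol%), t-Bu-BOX [2,2'-(propane-2,2-diyl)bis(4-tert-butyl-4,5-dihydro-1,3-oxazole), 6 mol%, whichever enantiomer gives 17], p-benzoquinone (1.5 equiv), CO (4 bar), MeOH/THF, 20 °C
Reagents that add atoms: none
Why: Proposed new method: a methoxycarbonyl–palladium species (from divalent palladium, methanol and CO) should add syn across C2=C3, placing CO2Me on C3 and palladium on the benzylic C2 as a π-benzyl complex stabilised by the electron-rich ring A, after which CO insertion with retention and methanolysis of the acyl–palladium release 17 and zerovalent palladium, which p-benzoquinone returns to divalent palladium. The closest known reaction types are the syn-specific bis-alkoxycarbonylation of 1,2-disubstituted alkenes with Pd(OCOCF3)2, achiral α-diimines and benzoquinone, and the enantioselective bis-methoxycarbonylation of styrene with chiral ligands; the new element is enantiocontrol on an internal Z alkene. No ring closes. The relative configuration at C2 and C3 follows from the Z geometry because both carbonyls arrive on the same face (erythro, 2R,3R or 2S,3S), and the absolute configuration is set by the enantioface choice of the C2-symmetric bis(oxazoline) on palladium. The step needs chemoselectivity over the prenyl alkene, secured by its trisubstituted, non-conjugated nature, needs insertion to outrun Z-to-E isomerisation, and has no regiochemical issue because the same group enters both carbons. The ring B phenol stays silylated so that it cannot add to the prenyl alkene by oxypalladation.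

Step 10
Reactants: 17 dimethyl (2R,3R)-2-[4-(triisopropylsilyloxy)phenyl]-3-{[4-(3-methylbut-2-enyl)-3-(triisopropylsilyloxy)phenyl]methyl}butanedioate
Product: 18 diacid (2R,3R)-2-[4-(triisopropylsilyloxy)phenyl]-3-{[4-(3-methylbut-2-enyl)-3-(triisopropylsilyloxy)phenyl]methyl}butanedioic acid
Conditions: Me3SnOH (10 equiv), 1,2-dichloroethane, 80 °C; then cold 5% aq. HCl wash
Reagents that add atoms: trimethyltin hydroxide, C[Sn](C)(C)O
Why: Ester hydrolysis with Me3SnOH (tin-assisted acyl substitution under nearly neutral conditions), chosen because it should cleave both methyl esters without epimerising the acidic benzylic C2–H and without removing the aryl silyl ethers, which hydroxide bases would do.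

Step 11
Reactants: 18 diacid (2R,3R)-2-[4-(triisopropylsilyloxy)phenyl]-3-{[4-(3-methylbut-2-enyl)-3-(triisopropylsilyloxy)phenyl]methyl}butanedioic acid
Product: 19 cis anhydride (3R,4R)-3-[4-(triisopropylsilyloxy)phenyl]-4-{[4-(3-methylbut-2-enyl)-3-(triisopropylsilyloxy)phenyl]methyl}oxolane-2,5-dione
Conditions: DCC, CH2Cl2, 0 to 20 °C; filtered and used crude
Reagents that add atoms: none
Why: Carbodiimide cyclodehydration of the 1,4-diacid to the five-membered anhydride, run without base so that the erythro diacid closes to the cis anhydride with both stereocentres untouched.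

Step 12
Reactants: 19 cis anhydride (3R,4R)-3-[4-(triisopropylsilyloxy)phenyl]-4-{[4-(3-methylbut-2-enyl)-3-(triisopropylsilyloxy)phenyl]methyl}oxolane-2,5-dione; 16 methanol
Product: 20 half-ester (2R,3R)-4-methoxy-4-oxo-2-[4-(triisopropylsilyloxy)phenyl]-3-{[4-(3-methylbut-2-enyl)-3-(triisopropylsilyloxy)phenyl]methyl}butanoic acid
Conditions: quinine (1.1 equiv), MeOH (3 equiv), toluene, −55 °C; then cold 1 M aq. HCl wash
Reagents that add atoms: none
Why: Cinchona-alkaloid-mediated methanolysis of a cis-2,3-disubstituted succinic anhydride (general-base delivery of methanol), in which quinine picks one carbonyl by the topology of the cis ring and not by the small steric difference between the two sides, its established sense on such anhydrides corresponding to attack at C4 here (its pseudoenantiomer quinidine would select C1), and no stereocentre is formed or disturbed at −55 °C.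

Step 13
Reactants: 20 half-ester (2R,3R)-4-methoxy-4-oxo-2-[4-(triisopropylsilyloxy)phenyl]-3-{[4-(3-methylbut-2-enyl)-3-(triisopropylsilyloxy)phenyl]methyl}butanoic acid
Product: 21 target (2R,3R)-2-(4-hydroxyphenyl)-3-{[3-hydroxy-4-(3-methylbut-2-enyl)phenyl]methyl}-4-methoxy-4-oxobutanoic acid
Conditions: TBAF, AcOH, THF, 0 °C
Reagents that add atoms: none
Why: Fluoride-induced desilylation of the two aryl silyl ethers (attack at silicon), buffered with acetic acid so that neither the methyl ester nor the C3 stereocentre is exposed to base and the prenylphenol meets no strong acid.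

**Compound list**

1 | methyl 4-bromo-3-hydroxybenzoate | COC(=O)c1ccc(Br)c(O)c1 | starting material
2 | methyl 4-bromo-3-(triisopropylsilyloxy)benzoate | COC(=O)c1ccc(Br)c(O[Si](C(C)C)(C(C)C)C(C)C)c1 | intermediate
3 | prenyl bromide (1-bromo-3-methylbut-2-ene) | CC(C)=CCBr | starting material
4 | prenylzinc bromide, (3-methylbut-2-enyl)zinc bromide | CC(C)=CC[Zn]Br | intermediate
5 | methyl 4-(3-methylbut-2-enyl)-3-(triisopropylsilyloxy)benzoate | COC(=O)c1ccc(CC=C(C)C)c(O[Si](C(C)C)(C(C)C)C(C)C)c1 | intermediate
6 | [4-(3-methylbut-2-enyl)-3-(triisopropylsilyloxy)phenyl]methanol | OCc1ccc(CC=C(C)C)c(O[Si](C(C)C)(C(C)C)C(C)C)c1 | intermediate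
7 | 4-(bromomethyl)-1-(3-methylbut-2-enyl)-2-(triisopropylsilyloxy)benzene | BrCc1ccc(CC=C(C)C)c(O[Si](C(C)C)(C(C)C)C(C)C)c1 | intermediate
8 | 4-hydroxybenzaldehyde | O=Cc1ccc(O)cc1 | starting material
9 | 4-(triisopropylsilyloxy)benzaldehyde | O=Cc1ccc(O[Si](C(C)C)(C(C)C)C(C)C)cc1 | intermediate
10 | 1-(2,2-dibromoethenyl)-4-(triisopropylsilyloxy)benzene | BrC(Br)=Cc1ccc(O[Si](C(C)C)(C(C)C)C(C)C)cc1 | intermediate
11 | lithium [4-(triisopropylsilyloxy)phenyl]acetylide | [Li]C#Cc1ccc(O[Si](C(C)C)(C(C)C)C(C)C)cc1 | intermediate
12 | {[4-(triisopropylsilyloxy)phenyl]ethynyl}zinc bromide | Br[Zn]C#Cc1ccc(O[Si](C(C)C)(C(C)C)C(C)C)cc1 | intermediate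
13 | 1-[4-(triisopropylsilyloxy)phenyl]-3-[4-(3-methylbut-2-enyl)-3-(triisopropylsilyloxy)phenyl]prop-1-yne | C(C#Cc1ccc(O[Si](C(C)C)(C(C)C)C(C)C)cc1)c1ccc(CC=C(C)C)c(O[Si](C(C)C)(C(C)C)C(C)C)c1 | intermediate
14 | (Z)-1-[4-(triisopropylsilyloxy)phenyl]-3-[4-(3-methylbut-2-enyl)-3-(triisopropylsilyloxy)phenyl]prop-1-ene | C(/C=C\c1ccc(O[Si](C(C)C)(C(C)C)C(C)C)cc1)c1ccc(CC=C(C)C)c(O[Si](C(C)C)(C(C)C)C(C)C)c1 | intermediate
15 | carbon monoxide | [C-]#[O+] | starting material
16 | methanol | CO | starting material
17 | dimethyl (2R,3R)-2-[4-(triisopropylsilyloxy)phenyl]-3-{[4-(3-methylbut-2-enyl)-3-(triisopropylsilyloxy)phenyl]methyl}butanedioate | COC(=O)[C@H](Cc1ccc(CC=C(C)C)c(O[Si](C(C)C)(C(C)C)C(C)C)c1)[C@@H](C(=O)OC)c1ccc(O[Si](C(C)C)(C(C)C)C(C)C)cc1 | intermediate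
18 | (2R,3R)-2-[4-(triisopropylsilyloxy)phenyl]-3-{[4-(3-methylbut-2-enyl)-3-(triisopropylsilyloxy)phenyl]methyl}butanedioic acid | OC(=O)[C@H](Cc1ccc(CC=C(C)C)c(O[Si](C(C)C)(C(C)C)C(C)C)c1)[C@@H](C(=O)O)c1ccc(O[Si](C(C)C)(C(C)C)C(C)C)cc1 | intermediate
19 | (3R,4R)-3-[4-(triisopropylsilyloxy)phenyl]-4-{[4-(3-methylbut-2-enyl)-3-(triisopropylsilyloxy)phenyl]methyl}oxolane-2,5-dione (cis) | O=C1[C@H](Cc2ccc(CC=C(C)C)c(O[Si](C(C)C)(C(C)C)C(C)C)c2)[C@H](c2ccc(O[Si](C(C)C)(C(C)C)C(C)C)cc2)C(=O)O1 | intermediate
20 | (2R,3R)-4-methoxy-4-oxo-2-[4-(triisopropylsilyloxy)phenyl]-3-{[4-(3-methylbut-2-enyl)-3-(triisopropylsilyloxy)phenyl]methyl}butanoic acid | COC(=O)[C@H](Cc1ccc(CC=C(C)C)c(O[Si](C(C)C)(C(C)C)C(C)C)c1)[C@@H](C(=O)O)c1ccc(O[Si](C(C)C)(C(C)C)C(C)C)cc1 | intermediate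
21 | (2R,3R)-2-(4-hydroxyphenyl)-3-{[3-hydroxy-4-(3-methylbut-2-enyl)phenyl]methyl}-4-methoxy-4-oxobutanoic acid | COC(=O)[C@H](Cc1ccc(CC=C(C)C)c(O)c1)[C@@H](C(=O)O)c1ccc(O)cc1 | target

**Step count and risks**

Total: 13 steps. Longest linear sequence: 11 steps (1–4, then 7–13).

Steps most likely to fail:

1. Step 9 (proposed new method). Enantioface selection on the internal alkene may be low. Reversible coordination or palladium hydride may also turn Z into E (which would lead to the threo diester) or move the double bond into conjugation with ring B before insertion. The fallback uses known chemistry, sets out from 14 and comes back at 20. The racemic, syn-specific bis-methoxycarbonylation of 1,2-disubstituted alkenes is run on 14 with Pd(OCOCF3)2 and the achiral ligand N,N'-bis(2,6-dimethylphenyl)butane-2,3-diimine (p-benzoquinone, CO 4 bar, MeOH/THF, 20 °C). It should give 17 together with its enantiomer, dimethyl (2S,3S)-2-[4-(triisopropylsilyloxy)phenyl]-3-{[4-(3-methylbut-2-enyl)-3-(triisopropylsilyloxy)phenyl]methyl}butanedioate F1. Steps 10 and 11 on this racemate give 18 and 19 beside the (2S,3S) diacid F2 and the (3S,4S) cis anhydride F3. The quinine methanolysis then acts as a parallel kinetic resolution, a known behaviour of chiral succinic anhydrides with cinchona alkaloids. Anhydride 19 opens at C4 to 20, whereas F3 opens at the carbonyl next to ring A to a constitutional isomer, the (2S,3S) half-ester with the methyl ester on the aryl-bearing side F4, which is removed by chromatography.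

2. Step 12. The alkaloid may fail to override the intrinsic preference of the anhydride, so that methanol enters at the C1 carbonyl, and the amine may epimerise the cis anhydride at the aryl-bearing C2. The fallback sets out from 17 and comes back at 20 without passing through 18 and 19, and makes no new compound. The two esters are told apart by rate at the diester stage through partial hydrolysis with Me3SnOH (about 1.5 equiv, 1,2-dichloroethane, 60 °C), stopped at the half-ester. The C1 ester is of the arylacetic type and is the more electrophilic, so it should be cleaved first; over-hydrolysed 18 and any regioisomer are separated by chromatography.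

3. Step 8. Hydrogen uptake may not stop at the alkene, and the palladium surface may scramble the Z geometry or shift the skipped double bond. The fallback avoids both alkyne and hydrogenation, sets out from 10 and 7 and comes back at 14. Palladium-catalysed hydrogenolysis of 10 (Bu3SnH, Pd(PPh3)4, toluene, 20 °C) removes the bromine trans to the aryl group and should give (Z)-1-(2-bromoethenyl)-4-(triisopropylsilyloxy)benzene F5. Zinc insertion into 7 (Zn dust, LiCl, THF, 0 °C) gives the benzylic reagent {[4-(3-methylbut-2-enyl)-3-(triisopropylsilyloxy)phenyl]methyl}zinc bromide F6. Negishi coupling of F5 and F6 (Pd(PPh3)4, THF, 20 °C) proceeds with retention of the alkene geometry and delivers 14.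

**Further compounds**

F1 | step 9 | dimethyl (2S,3S)-2-[4-(triisopropylsilyloxy)phenyl]-3-{[4-(3-methylbut-2-enyl)-3-(triisopropylsilyloxy)phenyl]methyl}butanedioate | COC(=O)[C@@H](Cc1ccc(CC=C(C)C)c(O[Si](C(C)C)(C(C)C)C(C)C)c1)[C@H](C(=O)OC)c1ccc(O[Si](C(C)C)(C(C)C)C(C)C)cc1
F2 | step 9 | (2S,3S)-2-[4-(triisopropylsilyloxy)phenyl]-3-{[4-(3-methylbut-2-enyl)-3-(triisopropylsilyloxy)phenyl]methyl}butanedioic acid | OC(=O)[C@@H](Cc1ccc(CC=C(C)C)c(O[Si](C(C)C)(C(C)C)C(C)C)c1)[C@H](C(=O)O)c1ccc(O[Si](C(C)C)(C(C)C)C(C)C)cc1
F3 | step 9 | (3S,4S)-3-[4-(triisopropylsilyloxy)phenyl]-4-{[4-(3-methylbut-2-enyl)-3-(triisopropylsilyloxy)phenyl]methyl}oxolane-2,5-dione (cis) | O=C1[C@@H](Cc2ccc(CC=C(C)C)c(O[Si](C(C)C)(C(C)C)C(C)C)c2)[C@@H](c2ccc(O[Si](C(C)C)(C(C)C)C(C)C)cc2)C(=O)O1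
F4 | step 9 | (2S,3S)-4-methoxy-4-oxo-3-[4-(triisopropylsilyloxy)phenyl]-2-{[4-(3-methylbut-2-enyl)-3-(triisopropylsilyloxy)phenyl]methyl}butanoic acid | OC(=O)[C@@H](Cc1ccc(CC=C(C)C)c(O[Si](C(C)C)(C(C)C)C(C)C)c1)[C@H](C(=O)OC)c1ccc(O[Si](C(C)C)(C(C)C)C(C)C)cc1
F0 | step 12 | none | none
F5 | step 8 | (Z)-1-(2-bromoethenyl)-4-(triisopropylsilyloxy)benzene | Br/C=C\c1ccc(O[Si](C(C)C)(C(C)C)C(C)C)cc1
F6 | step 8 | {[4-(3-methylbut-2-enyl)-3-(triisopropylsilyloxy)phenyl]methyl}zinc bromide | Br[Zn]Cc1ccc(CC=C(C)C)c(O[Si](C(C)C)(C(C)C)C(C)C)c1
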